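**Strategy.** The route rests on cutting the C3–C4 bond of ring C. Because the 2'-hydroxyl of ring B sits ortho to C1', C3 can be the exocyclic carbon of a ring-B ortho-quinone methide; a chiral triazolylidene carbene turns the ring-A aldehyde carbon (C4) into an acyl anion equivalent that adds to this methide carbon. One operation thus forms C3–C4, closes ring C and sets the C3 (S) stereocentre, while erasing the racemic centre of the precursor. That precursor is a racemic 2'-hydroxybenzylic p-tolyl sulfone whose benzylic carbon is linked through C2–O1 to a 4-(methoxymethoxy)salicylaldehyde, assembled from two benzaldehydes and prenyl bromide by Claisen rearrangement, epoxide opening and sulfinate exchange.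

Key step: step 10

Assumption: the sense of induction of the aminoindanol-derived triazolylidene in step 10 can only be assigned by analogy; the (5aR,10bS) salt is written, and its (5aS,10bR) antipode would be used should the (3R) ketone predominate. All benzylic carbinol, epoxide and sulfone centres before step 10 are racemic and are erased in the quinone methide.

Step 1
Reactants: 1 2,3,4-trihydroxybenzaldehyde; 2 prenyl bromide (1-bromo-3-methylbut-2-ene)
Product: 3 2,3-dihydroxy-4-[(3-methylbut-2-en-1-yl)oxy]benzaldehyde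
Conditions: NaHCO3 (1.5 equiv), NaI (cat.), DMF, 40 °C
Reagents that add atoms: none
Why: Williamson etherification under weak-base control: hydrogencarbonate ionises only the 4-OH, which is para to the formyl group and not hydrogen-bonded, so mono-O-prenylation at O4 is expected while the chelated 2-OH and the 3-OH stay free.

Step 2
Reactants: 3 2,3-dihydroxy-4-[(3-methylbut-2-en-1-yl)oxy]benzaldehyde
Product: 4 2-hydroxy-3-(methoxymethoxy)-4-[(3-methylbut-2-en-1-yl)oxy]benzaldehyde
Conditions: MOMCl (1.1 equiv), K2CO3 (1.5 equiv), acetone, 0 °C to rt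
Reagents that add atoms: chloromethyl methyl ether, COCCl
Why: Williamson-type O-alkylation in which the 2-OH stays untouched because it is tied up in the hydrogen bond to the formyl oxygen, the usual outcome when ortho-hydroxyaryl carbonyl compounds are treated with limited MOMCl.

Step 3
Reactants: 4 2-hydroxy-3-(methoxymethoxy)-4-[(3-methylbut-2-en-1-yl)oxy]benzaldehyde
Product: 5 2,4-dihydroxy-3-(methoxymethoxy)-5-(2-methylbut-3-en-2-yl)benzaldehyde
Conditions: N,N-diethylaniline, 190 °C, sealed tube, argon
Reagents that add atoms: none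
Why: Aromatic Claisen rearrangement: the [3,3] shift can only deliver the allyl unit to C5, the one free position ortho to O4, with allylic inversion that turns the prenyl ether into the 1,1-dimethylallyl group, and the basic solvent should hold back acid-promoted cyclisation of the new ortho-allylphenol.

Step 4
Reactants: 5 2,4-dihydroxy-3-(methoxymethoxy)-5-(2-methylbut-3-en-2-yl)benzaldehyde
Product: 6 2-hydroxy-4-methoxy-3-(methoxymethoxy)-5-(2-methylbut-3-en-2-yl)benzaldehyde
Conditions: MeI (1.1 equiv), K2CO3 (1.2 equiv), DMF, rt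
Reagents that add atoms: iodomethane, CI
Why: Williamson O-methylation with about one equivalent of base: the 4-OH para to the formyl group is the more acidic and is not chelated, so it should be methylated ahead of the hydrogen-bonded 2-OH.

Step 5
Reactants: 6 2-hydroxy-4-methoxy-3-(methoxymethoxy)-5-(2-methylbut-3-en-2-yl)benzaldehyde
Product: 7 4-methoxy-3-(methoxymethoxy)-5-(2-methylbut-3-en-2-yl)-2-(prop-2-en-1-yloxy)benzaldehyde
Conditions: allyl bromide (1.5 equiv), K2CO3 (2 equiv), DMF, 60 °C
Reagents that add atoms: allyl bromide (3-bromoprop-1-ene), C=CCBr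
Why: Williamson etherification under more forcing conditions caps the remaining chelated 2-OH as an allyl ether, a mask that survives ylide and base and can later be removed by palladium catalysis in the presence of the MOM ethers.

Step 6
Reactants: 7 4-methoxy-3-(methoxymethoxy)-5-(2-methylbut-3-en-2-yl)-2-(prop-2-en-1-yloxy)benzaldehyde
Product: 8 rac-2-[4-methoxy-3-(methoxymethoxy)-5-(2-methylbut-3-en-2-yl)-2-(prop-2-en-1-yloxy)phenyl]oxirane
Conditions: Me3S+ I− (1.3 equiv), NaH (1.3 equiv), DMSO/THF, 0 °C to rt; crude product used directly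
Reagents that add atoms: trimethylsulfonium iodide, C[S+](C)C.[I-]
Why: Corey–Chaykovsky epoxidation: dimethylsulfonium methylide adds to the aldehyde and the betaine closes to the terminal epoxide (racemic), the fully etherified ring tolerating the basic medium.

Step 7
Reactants: 9 2,4-dihydroxybenzaldehyde
Product: 10 2-hydroxy-4-(methoxymethoxy)benzaldehyde
Conditions: MOMCl (1.05 equiv), K2CO3 (1.5 equiv), acetone, 0 °C to rt
Reagents that add atoms: chloromethyl methyl ether, COCCl
Why: Selective Williamson-type protection: the 4-OH is alkylated while the 2-OH, hydrogen-bonded to the formyl group, remains free, as is standard for this compound.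

Step 8
Reactants: 8 rac-2-[4-methoxy-3-(methoxymethoxy)-5-(2-methylbut-3-en-2-yl)-2-(prop-2-en-1-yloxy)phenyl]oxirane; 10 2-hydroxy-4-(methoxymethoxy)benzaldehyde
Product: 11 rac-2-{2-hydroxy-2-[4-methoxy-3-(methoxymethoxy)-5-(2-methylbut-3-en-2-yl)-2-(prop-2-en-1-yloxy)phenyl]ethoxy}-4-(methoxymethoxy)benzaldehyde
Conditions: 10 (1.3 equiv), Cs2CO3 (0.3 equiv), DMF, 80 °C
Reagents that add atoms: none
Why: Base-mediated SN2 ring opening of the aryl oxirane by the phenoxide of 10 at the unhindered terminal carbon should give the secondary benzylic alcohol, the catalytic base being regenerated by proton transfer from 10 to the product alkoxide.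

Step 9
Reactants: 11 rac-2-{2-hydroxy-2-[4-methoxy-3-(methoxymethoxy)-5-(2-methylbut-3-en-2-yl)-2-(prop-2-en-1-yloxy)phenyl]ethoxy}-4-(methoxymethoxy)benzaldehyde
Product: 13 rac-2-{2-[2-hydroxy-4-methoxy-3-(methoxymethoxy)-5-(2-methylbut-3-en-2-yl)phenyl]-2-[(4-methylphenyl)sulfonyl]ethoxy}-4-(methoxymethoxy)benzaldehyde, via free phenol benzylic alcohol 12 (not isolated)
Conditions: Pd(PPh3)4 (5 mol%), p-TolSO2H (4 equiv), CH2Cl2, 0 °C to rt
Reagents that add atoms: p-toluenesulfinic acid, Cc1ccc(cc1)S(=O)O
Why: Tsuji–Trost-type deallylation (zerovalent palladium ionises the aryl allyl ether and sulfinate captures the allyl fragment) frees the 2'-phenol, after which the ortho-hydroxybenzylic alcohol ionises under the same sulfinic acid and is trapped at sulfur (SN1-type substitution through the benzylic cation) to give the sulfone, the aryl MOM ethers being expected to tolerate this weak acid in an aprotic solvent.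

Step 10
Reactants: 13 rac-2-{2-[2-hydroxy-4-methoxy-3-(methoxymethoxy)-5-(2-methylbut-3-en-2-yl)phenyl]-2-[(4-methylphenyl)sulfonyl]ethoxy}-4-(methoxymethoxy)benzaldehyde
Product: 15 (3S)-3-[2-hydroxy-4-methoxy-3-(methoxymethoxy)-5-(2-methylbut-3-en-2-yl)phenyl]-7-(methoxymethoxy)-2,3-dihydro-4H-chromen-4-one, via ortho-quinone methide 14 (not isolated)
Conditions: (5aR,10bS)-2-(pentafluorophenyl)-5a,10b-dihydro-4H,6H-indeno[2,1-b][1,2,4]triazolo[4,3-d][1,4]oxazin-2-ium tetrafluoroborate (20 mol%), Cs2CO3 (1.2 equiv), 4 Å MS, toluene (0.02 M), 0 °C; AcOH quench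
Reagents that add atoms: none
Why: Proposed new method: carbonate deprotonates the 2'-phenol, which expels p-toluenesulfinate to give ortho-quinone methide 14, while the triazolylidene adds to the ring-A aldehyde and, after proton transfer, the resulting enaminol attacks the methide carbon, rearomatising ring B before the carbene is released from the C4 ketone. The closest known reactions are the asymmetric intramolecular Stetter cyclisation of salicylaldehyde-derived ethers to chroman-4-ones and the carbene-catalysed intermolecular acylation of ortho-quinone methides generated from 2-(1-sulfonylalkyl)phenols. Ring C closes in a 6-exo-trig mode, the O1–C2 tether holding the acyl anion equivalent within reach of C3 so that intramolecular capture should outrun benzoin coupling at high dilution. The new C3 stereocentre is set under catalyst control: the indane wall of the aminoindanol-derived carbene blocks one face of the enaminol, so a single face of the planar methide carbon is engaged, and both enantiomers of the racemic sulfone converge on one product. The step needs 1,4-elimination of sulfinate rather than β-elimination of the aryloxide, and a configurationally stable product; the phenol, far more acidic than the α-sulfonyl C–H, secures the first, and storage of residual base as the 2'-phenoxide, low temperature and the acetic acid quench should protect the C3–H.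

Step 11
Reactants: 15 (3S)-3-[2-hydroxy-4-methoxy-3-(methoxymethoxy)-5-(2-methylbut-3-en-2-yl)phenyl]-7-(methoxymethoxy)-2,3-dihydro-4H-chromen-4-one
Product: 16 (3S)-3-[2,3-dihydroxy-4-methoxy-5-(2-methylbut-3-en-2-yl)phenyl]-7-hydroxy-2,3-dihydro-4H-chromen-4-one
Conditions: HCl (1.25 M in MeOH), 0 °C to rt, short contact; NaHCO3 work-up
Reagents that add atoms: none
Why: Acid-catalysed acetal solvolysis should release both phenols as dimethoxymethane; dilute acid, low temperature and short contact are chosen so that acid-mediated enolisation at C3 and cyclodehydration of the 2'-hydroxy ketone do not erode the stereocentre, and the 1,1-dimethylallyl group has no free ortho-hydroxyl to cyclise onto.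

**Compound list**

1 | 2,3,4-trihydroxybenzaldehyde | O=Cc1ccc(O)c(O)c1O | starting material
2 | prenyl bromide (1-bromo-3-methylbut-2-ene) | CC(C)=CCBr | starting material
3 | 2,3-dihydroxy-4-[(3-methylbut-2-en-1-yl)oxy]benzaldehyde | O=Cc1ccc(OCC=C(C)C)c(O)c1O | intermediate
4 | 2-hydroxy-3-(methoxymethoxy)-4-[(3-methylbut-2-en-1-yl)oxy]benzaldehyde | O=Cc1ccc(OCC=C(C)C)c(OCOC)c1O | intermediate
5 | 2,4-dihydroxy-3-(methoxymethoxy)-5-(2-methylbut-3-en-2-yl)benzaldehyde | O=Cc1cc(C(C)(C)C=C)c(O)c(OCOC)c1O | intermediate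
6 | 2-hydroxy-4-methoxy-3-(methoxymethoxy)-5-(2-methylbut-3-en-2-yl)benzaldehyde | O=Cc1cc(C(C)(C)C=C)c(OC)c(OCOC)c1O | intermediate
7 | 4-methoxy-3-(methoxymethoxy)-5-(2-methylbut-3-en-2-yl)-2-(prop-2-en-1-yloxy)benzaldehyde | O=Cc1cc(C(C)(C)C=C)c(OC)c(OCOC)c1OCC=C | intermediate
8 | rac-2-[4-methoxy-3-(methoxymethoxy)-5-(2-methylbut-3-en-2-yl)-2-(prop-2-en-1-yloxy)phenyl]oxirane | C=CCOc1c(C2CO2)cc(C(C)(C)C=C)c(OC)c1OCOC | intermediate
9 | 2,4-dihydroxybenzaldehyde | O=Cc1ccc(O)cc1O | starting material
10 | 2-hydroxy-4-(methoxymethoxy)benzaldehyde | O=Cc1ccc(OCOC)cc1O | intermediate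
11 | rac-2-{2-hydroxy-2-[4-methoxy-3-(methoxymethoxy)-5-(2-methylbut-3-en-2-yl)-2-(prop-2-en-1-yloxy)phenyl]ethoxy}-4-(methoxymethoxy)benzaldehyde | C=CCOc1c(C(O)COc2cc(OCOC)ccc2C=O)cc(C(C)(C)C=C)c(OC)c1OCOC | intermediate
12 | rac-2-{2-hydroxy-2-[2-hydroxy-4-methoxy-3-(methoxymethoxy)-5-(2-methylbut-3-en-2-yl)phenyl]ethoxy}-4-(methoxymethoxy)benzaldehyde | Oc1c(C(O)COc2cc(OCOC)ccc2C=O)cc(C(C)(C)C=C)c(OC)c1OCOC | intermediate (not isolated)
13 | rac-2-{2-[2-hydroxy-4-methoxy-3-(methoxymethoxy)-5-(2-methylbut-3-en-2-yl)phenyl]-2-[(4-methylphenyl)sulfonyl]ethoxy}-4-(methoxymethoxy)benzaldehyde | Cc1ccc(cc1)S(=O)(=O)C(COc1cc(OCOC)ccc1C=O)c1cc(C(C)(C)C=C)c(OC)c(OCOC)c1O | intermediate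
14 | 2-{2-[4-methoxy-5-(methoxymethoxy)-3-(2-methylbut-3-en-2-yl)-6-oxocyclohexa-2,4-dien-1-ylidene]ethoxy}-4-(methoxymethoxy)benzaldehyde (ortho-quinone methide, alkene geometry not defined) | O=Cc1ccc(OCOC)cc1OCC=C1C=C(C(C)(C)C=C)C(OC)=C(OCOC)C1=O | intermediate (not isolated)
15 | (3S)-3-[2-hydroxy-4-methoxy-3-(methoxymethoxy)-5-(2-methylbut-3-en-2-yl)phenyl]-7-(methoxymethoxy)-2,3-dihydro-4H-chromen-4-one | C=CC(C)(C)c1cc([C@H]2COc3cc(OCOC)ccc3C2=O)c(O)c(OCOC)c1OC | intermediate
16 | (3S)-3-[2,3-dihydroxy-4-methoxy-5-(2-methylbut-3-en-2-yl)phenyl]-7-hydroxy-2,3-dihydro-4H-chromen-4-one | C=CC(C)(C)c1cc([C@H]2COc3cc(O)ccc3C2=O)c(O)c(O)c1OC | target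

**Step count.** Total: 11 steps. Longest linear sequence: 10 steps (steps 1–6 and 8–11).

**Steps most likely to fail**

Step 10. The enaminol may fail to intercept the quinone methide: intermolecular benzoin coupling, carbene addition to the methide or a 1,5-hydrogen shift of the methide could win. Facial selectivity may also be poor, or C3 may epimerise under base. The fallback uses only known chemistry, sets out from epoxide 8 and returns at 15.
- Epoxide 8 is isomerised with catalytic InCl3 (Meinwald rearrangement) to the arylacetaldehyde F1.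
- 1-Bromo-2,4-bis(methoxymethoxy)benzene F2 (from 4-bromoresorcinol, MOMCl, K2CO3) is lithiated with n-BuLi, transmetalated with CeCl3 and added to F1 to give the secondary alcohol F3.
- Dess–Martin oxidation gives the deoxybenzoin F4.
- Brief cold methanolic HCl removes the MOM ether ortho to the ketone, which chelation makes the most labile, and gives the 2-hydroxy deoxybenzoin F5.
- Condensation with N,N-dimethylformamide dimethyl acetal in warm toluene closes the isoflavone F6.
- Asymmetric transfer hydrogenation with RuCl(p-cymene)(TsDPEN) and HCO2H/Et3N reduces the enone and then the ketone under dynamic kinetic resolution. The ligand enantiomer is chosen to give the cis-(3S,4S)-isoflavan-4-ol F7.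
- Buffered Dess–Martin oxidation returns the C4 ketone without touching C3 and gives the allyl-protected (3S)-isoflavanone F8.
- Pd(PPh3)4 and morpholine remove the allyl ether to give 15.

Step 8. Attack by the chelated, weakly nucleophilic salicylaldehyde phenoxide may be sluggish. The heat- and acid-sensitive epoxide could then rearrange, or be opened at the benzylic carbon. The fallback reverses the roles of the partners, sets out from 8 and returns at 11.
- Epoxide 8 is hydrolysed with KOH in DMSO/H2O at 80 °C to the 1,2-diol F9.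
- 2-Fluoro-4-(methoxymethoxy)benzaldehyde F10 is made from commercial 2-fluoro-4-hydroxybenzaldehyde with MOMCl and K2CO3.
- The primary alkoxide of F9 (NaH, 1.0 equiv, DMF, 0 °C to rt) displaces the fluoride ortho to the formyl group of F10 by nucleophilic aromatic substitution. This should give 11 with the ether oxygen on the terminal carbon.

Step 3. The first-formed ortho-(1,1-dimethylallyl)phenol may react further at 190 °C, by abnormal Claisen isomerisation or by cyclisation of the phenol onto the alkene. Thermal loss of the prenyl group is also possible. The fallback installs the side chain by cross-coupling, sets out from 1 and returns at 6, replacing steps 1–4.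
- Compound 1 is methylated at O4 (MeI, Li2CO3, DMF) to 2,3-dihydroxy-4-methoxybenzaldehyde F11.
- Selective MOM protection of the unchelated 3-OH (MOMCl, K2CO3, acetone) gives F12.
- NBS in MeCN at 0 °C brominates C5, which is para to the 2-OH and ortho to the methoxy group, to give the aryl bromide F13.
- Ligand-controlled γ-selective Suzuki–Miyaura coupling with 4,4,5,5-tetramethyl-2-(3-methylbut-2-en-1-yl)-1,3,2-dioxaborolane (Pd(OAc)2, bulky biarylphosphine, K3PO4, THF/H2O) should deliver the 1,1-dimethylallyl group at C5 and give 6.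

**Further compounds**

F1 | step 10 | 2-[4-methoxy-3-(methoxymethoxy)-5-(2-methylbut-3-en-2-yl)-2-(prop-2-en-1-yloxy)phenyl]acetaldehyde | C=CCOc1c(CC=O)cc(C(C)(C)C=C)c(OC)c1OCOC
F2 | step 10 | 1-bromo-2,4-bis(methoxymethoxy)benzene | COCOc1ccc(Br)c(OCOC)c1
F3 | step 10 | rac-1-[2,4-bis(methoxymethoxy)phenyl]-2-[4-methoxy-3-(methoxymethoxy)-5-(2-methylbut-3-en-2-yl)-2-(prop-2-en-1-yloxy)phenyl]ethan-1-ol | C=CCOc1c(CC(O)c2ccc(OCOC)cc2OCOC)cc(C(C)(C)C=C)c(OC)c1OCOC
F4 | step 10 | 1-[2,4-bis(methoxymethoxy)phenyl]-2-[4-methoxy-3-(methoxymethoxy)-5-(2-methylbut-3-en-2-yl)-2-(prop-2-en-1-yloxy)phenyl]ethan-1-one | C=CCOc1c(CC(=O)c2ccc(OCOC)cc2OCOC)cc(C(C)(C)C=C)c(OC)c1OCOC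
F5 | step 10 | 1-[2-hydroxy-4-(methoxymethoxy)phenyl]-2-[4-methoxy-3-(methoxymethoxy)-5-(2-methylbut-3-en-2-yl)-2-(prop-2-en-1-yloxy)phenyl]ethan-1-one | C=CCOc1c(CC(=O)c2ccc(OCOC)cc2O)cc(C(C)(C)C=C)c(OC)c1OCOC
F6 | step 10 | 3-[4-methoxy-3-(methoxymethoxy)-5-(2-methylbut-3-en-2-yl)-2-(prop-2-en-1-yloxy)phenyl]-7-(methoxymethoxy)-4H-chromen-4-one | C=CCOc1c(C2=COc3cc(OCOC)ccc3C2=O)cc(C(C)(C)C=C)c(OC)c1OCOC
F7 | step 10 | (3S,4S)-3-[4-methoxy-3-(methoxymethoxy)-5-(2-methylbut-3-en-2-yl)-2-(prop-2-en-1-yloxy)phenyl]-7-(methoxymethoxy)-3,4-dihydro-2H-chromen-4-ol | C=CCOc1c([C@H]2COc3cc(OCOC)ccc3[C@H]2O)cc(C(C)(C)C=C)c(OC)c1OCOC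
F8 | step 10 | (3S)-3-[4-methoxy-3-(methoxymethoxy)-5-(2-methylbut-3-en-2-yl)-2-(prop-2-en-1-yloxy)phenyl]-7-(methoxymethoxy)-2,3-dihydro-4H-chromen-4-one | C=CCOc1c([C@H]2COc3cc(OCOC)ccc3C2=O)cc(C(C)(C)C=C)c(OC)c1OCOC
F9 | step 8 | rac-1-[4-methoxy-3-(methoxymethoxy)-5-(2-methylbut-3-en-2-yl)-2-(prop-2-en-1-yloxy)phenyl]ethane-1,2-diol | C=CCOc1c(C(O)CO)cc(C(C)(C)C=C)c(OC)c1OCOC
F10 | step 8 | 2-fluoro-4-(methoxymethoxy)benzaldehyde | O=Cc1ccc(OCOC)cc1F
F11 | step 3 | 2,3-dihydroxy-4-methoxybenzaldehyde | O=Cc1ccc(OC)c(O)c1O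
F12 | step 3 | 2-hydroxy-4-methoxy-3-(methoxymethoxy)benzaldehyde | O=Cc1ccc(OC)c(OCOC)c1O
F13 | step 3 | 5-bromo-2-hydroxy-4-methoxy-3-(methoxymethoxy)benzaldehyde | O=Cc1cc(Br)c(OC)c(OCOC)c1O
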